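The data are calculated for an exercise, and the scatter is random.

In this closed, stirred vessel, at constant volume and fixed temperature, grey and teal get the same charge and differ in the bath.

all flasks: partner 0.576 M

|  | starting material | protic impurity | temperature | remark | time |
|---|---|---|---|---|---|
| alpha | 0.96 M | 0.024 M | 10 °C | run made earlier |  |
| epsilon | 0.96 M | 0.036 M | 21 °C | run made earlier |  |
| gamma | 1.4 M | 0.048 M | 10 °C | run made earlier |  |
| grey | 0.96 M | 0.0480 M | 5 °C |  | 15 min |
| teal | 0.96 M | 0.0480 M | 25 °C |  | 15 min |

- alpha (time / min: target / %): 0.667: 13.5; 1.50: 23.4; 4.00: 34.7; 10.0: 36.3
- epsilon (time / min: target / %): 1.00: 28.4; 2.50: 36.3; 5.00: 36.0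
- gamma (time / min: target / %): 1.00: 16.1; 3.00: 26.1; 6.00: 27.1; 10.0: 26.9

(scatter of a reading: 0.3 percentage points)

- the flask with the highest amount of target, in percent of the starting material charged ("all alike" if they lie within 1.5 percentage points) (grey / teal / all alike)
- final target, as a percentage of the starting material charged, in grey
- final target, as a percentage of the starting material charged, in teal

Keep the books in fractions of the starting material charged, and follow the partner, the limiting reagent by the charge, of which less is charged than of starting material. The first entry is my own assumption: the protic impurity takes partner one for one, which leaves free partner at 55.0%. The second entry is the coupling, taken as reversible with target and by-product in equal amounts. The earlier plateaus suggest a quotient near unity, so target squared equals the starting material pool times the partner left. Solving gives 35.5%, the plateau share: free partner over the sum of free partner and starting material charged. The books then close with target at that share, partner left at 19.5% and the pool at 64.5%, a pool that carries no entry for self-condensation.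

The share gives 36.5% for alpha against a last reading of 36.3%, 36.0% for epsilon against 36.0%, and 27.4% for gamma against 26.9%. I therefore commit to the share for grey. I give teal the same number with less trust, since the epsilon readings stop at 5.00 min and 21 °C, while teal stands longer, 15 min, and hotter, at 25 °C. The forecast, holding that “the starting material runs out”, where my books keep a pool of it, says 35% for grey, 35.7% for teal and all alike.

The flasks give 35.9% in grey and 30.7% in teal, so grey holds more.

    partner + protic impurity → quenched reagent (k = 3.00 /M/min, Ea = 53.0 kJ/mol)
    2 starting material → self-condensation product (k = 0.0160 /M/min, Ea = 62.0 kJ/mol)
    starting material + partner ⇌ target + by-product (K = 1.40, k = 0.290 /M/min, Ea = 55.0 kJ/mol, ΔH = 2.00 kJ/mol)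
    crystals ⇌ target, rate k4*(cs4 - [target]) while solid is left; crystals form when [target] > cs4 (solubility = 0.650 M, k = 0.460 /min)
    (constants at 5 °C)

Grey lies 0.40 percentage points above the share and teal 4.8 points below it. At 15.0 min, teal's books read starting material 25.2%, target 30.7% and self-condensation product 44.0%, while grey's read 47.2%, 35.9% and 16.8%, so teal holds more of the unbooked entry than grey. A neighbouring flask, grey with the starting material cut to 0.24 M, has free partner at 220% of its charge, so its share is 68.8%. That flask gives 68.5% target.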